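**Retrosynthetic overview**

1. Target 29 ⇒ bromide 26 by a C9–C10 disconnection: a photoredox radical ring closure of a butenolide-stabilised allyl radical (C9) onto the γ-terminus (C10) of a ring A silyl dienol ether. This closes the ten-membered ring last, sets C10 and releases the enone.
2. 26 ⇒ East alkylborane (from 11) + West (Z)-vinyl bromide 22, joined at C4–C5 by B-alkyl Suzuki coupling.
3. East 11: ring A is made first by a catalytic asymmetric Diels–Alder reaction (C1, C14), followed by asymmetric vinylation (C2) and a singlet-oxygen ene/Kornblum–DeLaMare sequence (C13 ketone, C11=C12).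
4. West 22: but-2-yn-1-ol gives a (Z)-bromoenal; asymmetric propynylation sets C7, and alkoxide-directed carbomagnesiation/carboxylation builds the butenolide.
5. Ring order: ring A, then the butenolide, then the ten-membered ring.

Assumption: carbons carry briarane numbers (C1 quaternary, C2 propanoate carbinol, C5=C6, C7 lactone carbinol, C8=C17 butenolide alkene, C9 CH2, C10 ring-fusion CH, C11=C12–C13=O, C14 acetate carbinol), and the SMILES is read as 1R,2S,5Z,7R,10R,14S.

**Route**

Step 1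
Reactants: 1 (E)-pent-2-enal
Product: 2 (1E,3E)-1-[(tert-butyldimethylsilyl)oxy]penta-1,3-diene
Conditions: TBSOTf, Et3N, Et2O, 0 °C → rt
Reagents that add atoms: tert-butyldimethylsilyl trifluoromethanesulfonate, CC(C)(C)[Si](C)(C)OS(=O)(=O)C(F)(F)F
Why: Soft γ-enolisation of the enal (silyl triflate/amine) gives the 1-siloxydiene, mainly as the (1E,3E) isomer, which is the only isomer that reacts in step 2.

Step 2
Reactants: 2 (1E,3E)-1-[(tert-butyldimethylsilyl)oxy]penta-1,3-diene; 3 methacrolein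
Product: 4 (1S,2R,5R)-2-[(tert-butyldimethylsilyl)oxy]-1,5-dimethylcyclohex-3-ene-1-carbaldehyde
Conditions: (4S)-2-butyl-4-(1H-indol-3-ylmethyl)-3-tosyl-1,3,2-oxazaborolidin-5-one (10 mol %), CH2Cl2, −78 °C
Reagents that add atoms: none
Why: Catalytic enantioselective Diels–Alder reaction in which the siloxy group makes C11 the nucleophilic terminus (C11–C10 and C14–C1 bonds), the formyl-endo transition state puts OTBS cis to CHO, and the indole-shielded, boron-bound enal is attacked on the face that gives 1S (the sense known for this catalyst with 2-substituted acroleins); the C11 centre is destroyed later.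

Step 3
Reactants: 4 (1S,2R,5R)-2-[(tert-butyldimethylsilyl)oxy]-1,5-dimethylcyclohex-3-ene-1-carbaldehyde
Product: 6 (1S)-1-[(1R,2R,5R)-2-[(tert-butyldimethylsilyl)oxy]-1,5-dimethylcyclohex-3-en-1-yl]prop-2-en-1-yl propanoate, via vinylzinc alkoxide 5 (not isolated)
Conditions: (CH2=CH)2Zn (salt-free, 1.5 equiv), (−)-MIB [(2S)-3-exo-morpholinoisoborneol, 10 mol %], toluene, −20 → 0 °C; then EtCOCl, pyridine, 0 °C
Reagents that add atoms: divinylzinc, C=C[Zn]C=C; propanoyl chloride, CCC(=O)Cl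
Why: Amino-alcohol-catalysed vinylzinc addition (Noyori–Oppolzer type) delivers vinyl to the Si face of the aldehyde, which is also the Felkin–Anh face (siloxy-bearing C14 anti, attack past the methyl group), so C2 is set as S, and the zinc alkoxide is acylated in the same flask.

Step 4
Reactants: 6 (1S)-1-[(1R,2R,5R)-2-[(tert-butyldimethylsilyl)oxy]-1,5-dimethylcyclohex-3-en-1-yl]prop-2-en-1-yl propanoate
Product: 8 (1S)-1-[(1R,2R,5R)-2-(acetyloxy)-1,5-dimethylcyclohex-3-en-1-yl]prop-2-en-1-yl propanoate, via free C14 alcohol 7 (not isolated)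
Conditions: HF·pyridine, pyridine/THF, 0 °C → rt; then Ac2O, DMAP, rt
Reagents that add atoms: acetic anhydride, CC(=O)OC(C)=O
Why: Fluoride desilylation and DMAP-catalysed acetylation in one pot exchange the silyl group (needed for regiocontrol in step 2) for the C14 acetate of the target with retention, since the C–O bond is never broken.

Step 5
Reactants: 8 (1S)-1-[(1R,2R,5R)-2-(acetyloxy)-1,5-dimethylcyclohex-3-en-1-yl]prop-2-en-1-yl propanoate
Product: 10 (1S)-1-[(1R,6S)-6-(acetyloxy)-1,3-dimethyl-5-oxocyclohex-3-en-1-yl]prop-2-en-1-yl propanoate, via allylic C13 hydroperoxide 9 (not isolated)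
Conditions: O2, tetraphenylporphyrin (1 mol %), visible light, Ac2O, pyridine, DMAP (cat.), CH2Cl2, 0 °C → rt
Reagents that add atoms: dioxygen, O=O
Why: Schenck ene reaction followed by Kornblum–DeLaMare elimination: singlet oxygen bonds to C13 on the face anti to the C14 acetate while removing the tertiary allylic C11–H (the C14–H is deactivated by the acetoxy group), which moves the alkene to C11=C12, and the acetylated hydroperoxide collapses to the enone; the monosubstituted vinyl group is inert to singlet oxygen.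

Step 6
Reactants: 10 (1S)-1-[(1R,6S)-6-(acetyloxy)-1,3-dimethyl-5-oxocyclohex-3-en-1-yl]prop-2-en-1-yl propanoate
Product: 11 (1S)-1-[(1R,6S)-6-(acetyloxy)-5-[(tert-butyldimethylsilyl)oxy]-1,3-dimethylcyclohexa-2,4-dien-1-yl]prop-2-en-1-yl propanoate
Conditions: TBSOTf (1.3 equiv), Et3N, CH2Cl2, −78 → 0 °C
Reagents that add atoms: tert-butyldimethylsilyl trifluoromethanesulfonate, CC(C)(C)[Si](C)(C)OS(=O)(=O)C(F)(F)F
Why: Soft enolisation gives the linear endocyclic dienol ether by γ-deprotonation at C10, because the α′ C14–H is pseudoequatorial (acetate axial, side chain equatorial) and would lead to a strained tetrasubstituted enediol derivative, and the triethylammonium triflate formed equilibrates any exocyclic isomer to the endocyclic one (as in β-isophorone).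

Step 7
Reactants: 12 but-2-yn-1-ol
Product: 14 (2Z)-3-bromobut-2-en-1-ol, via cyclic vinylalanate 13 (not isolated)
Conditions: NaAlH2(OCH2CH2OCH3)2, THF, 0 °C → rt; then NBS, −78 °C
Reagents that add atoms: N-bromosuccinimide, O=C1CCC(=O)N1Br
Why: Hydroxyl-directed trans-hydroalumination puts aluminium on C3 cis to the CH2O group, and bromodealumination with retention gives the Z bromide that fixes the 5Z geometry of the target.

Step 8
Reactants: 14 (2Z)-3-bromobut-2-en-1-ol
Product: 15 (2Z)-3-bromobut-2-enal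
Conditions: MnO2, CH2Cl2, rt
Reagents that add atoms: none
Why: Neutral MnO2 oxidation of the allylic alcohol gives the enal without Z to E isomerisation.

Step 9
Reactants: 15 (2Z)-3-bromobut-2-enal; 16 propyne
Product: 17 (2Z,4R)-2-bromohept-2-en-5-yn-4-ol
Conditions: Me2Zn (3 equiv), (S,S)-ProPhenol (10 mol %), Ph3PO (20 mol %), toluene, 4 °C
Reagents that add atoms: none
Why: Trost dinuclear-zinc ProPhenol alkynylation, which is 1,2-selective for enals, delivers propynyl under ligand control to the Si face and sets C7 as R (the ligand antipode is the one that gives Si-face delivery).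

Step 10
Reactants: 17 (2Z,4R)-2-bromohept-2-en-5-yn-4-ol
Product: 20 (5R)-5-[(1Z)-2-bromoprop-1-en-1-yl]-4-ethenyl-3-methylfuran-2(5H)-one, via oxamagnesacycle 18 (not isolated), via hydroxy acid 19 (not isolated)
Conditions: CH2=CHMgCl (4 equiv), THF/cyclohexane, reflux; then CO2, −20 °C → rt; 1 M HCl
Reagents that add atoms: vinylmagnesium chloride, C=C[Mg]Cl; carbon dioxide, O=C=O
Why: Alkoxide-directed anti-carbomagnesiation of the propargylic alcohol (Duboudin–Fallis) adds vinyl to the proximal alkyne carbon C8 and leaves magnesium on C17 in a five-membered chelate, which is carboxylated with retention and lactonises on acidification; C7 is untouched and the vinyl bromide is inert to the Grignard reagent without a transition metal.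

Step 11
Reactants: 20 (5R)-5-[(1Z)-2-bromoprop-1-en-1-yl]-4-ethenyl-3-methylfuran-2(5H)-one
Product: 22 (5R)-5-[(1Z)-2-bromoprop-1-en-1-yl]-4-(hydroxymethyl)-3-methylfuran-2(5H)-one, via C9 aldehyde 21 (not isolated)
Conditions: OsO4 (2 mol %), NaIO4, 2,6-lutidine, dioxane/H2O, rt; then NaBH4, 0 °C
Reagents that add atoms: sodium periodate, [Na+].[O-]I(=O)(=O)=O
Why: Lemieux–Johnson cleavage takes the only reactive alkene (the terminal vinyl; the tetrasubstituted butenolide alkene and the vinyl bromide are deactivated towards OsO4), and borohydride reduces the resulting aldehyde faster than the lactone, giving the C9 alcohol.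

Step 12
Reactants: 11 (1S)-1-[(1R,6S)-6-(acetyloxy)-5-[(tert-butyldimethylsilyl)oxy]-1,3-dimethylcyclohexa-2,4-dien-1-yl]prop-2-en-1-yl propanoate; 22 (5R)-5-[(1Z)-2-bromoprop-1-en-1-yl]-4-(hydroxymethyl)-3-methylfuran-2(5H)-one
Product: 24 (1S,4Z)-1-[(1R,6S)-6-(acetyloxy)-5-[(tert-butyldimethylsilyl)oxy]-1,3-dimethylcyclohexa-2,4-dien-1-yl]-5-[(2R)-3-(hydroxymethyl)-4-methyl-5-oxo-2,5-dihydrofuran-2-yl]-4-methylpent-4-en-1-yl propanoate, via C4 alkylborane 23 (not isolated)
Conditions: 9-BBN, THF, 0 °C → rt; then 22, Pd(OAc)2 (5 mol %), SPhos (10 mol %), K3PO4 (3 M aq), THF, rt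
Reagents that add atoms: none
Why: 9-BBN hydroborates only the monosubstituted alkene, at C4 (the ketone is masked as the silyl dienol ether and esters are inert), and B-alkyl Suzuki–Miyaura coupling with the vinyl bromide forms C4–C5 with retention of the Z geometry.

Step 13
Reactants: 24 the seco alcohol of step 12
Product: 26 (1S,4Z)-1-[(1R,6S)-6-(acetyloxy)-5-[(tert-butyldimethylsilyl)oxy]-1,3-dimethylcyclohexa-2,4-dien-1-yl]-5-[(2R)-3-(bromomethyl)-4-methyl-5-oxo-2,5-dihydrofuran-2-yl]-4-methylpent-4-en-1-yl propanoate, via allylic mesylate 25 (not isolated)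
Conditions: MsCl, iPr2NEt, CH2Cl2, −20 °C; then LiBr, THF, 0 °C
Reagents that add atoms: lithium bromide, [Li+].[Br-]
Why: Mesylation and SN2 displacement by bromide convert the primary allylic alcohol into the radical precursor without any electrophilic bromine source, so the silyl dienol ether survives.

Step 14
Reactants: 26 the seco bromide of step 13
Product: 29 target CNP0109273.3, (1R,2S,5Z,7R,10R,14S)-14-acetoxy-13-oxo-2-propanoyloxybriara-5,8(17),11-trien-19,7-olide, via C9 allyl radical 27 (not isolated), via silyloxocarbenium ion 28 (not isolated)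
Conditions: fac-Ir(ppy)3 (2 mol %), 2,6-lutidine, degassed MeCN (1 mM, slow addition), 450 nm LEDs, rt
Reagents that add atoms: none
Why: Proposed new method: excited Ir(ppy)3 reduces the allylic bromide to a butenolide-stabilised, electrophilic allyl radical that adds through its CH2 terminus (C9) to the γ-carbon C10 of the electron-rich dienol ether, the siloxyallyl radical is oxidised by tetravalent iridium to the silyloxocarbenium ion, and loss of the silyl group to bromide gives the enone; the bond forms anti to the pseudoaxial C1–C2 bond (the alternative with axial methyl is eclipsed or screened by the axial C14 acetate), giving the trans ring fusion with C10 R, and the closest known reactions are the intermolecular photoredox alkylation of silyl enol and dienol ethers with α-bromocarbonyl compounds and atom-transfer radical macrocyclisations.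

**Compound list**

1 | (E)-pent-2-enal | CC/C=C/C=O | starting material
2 | (1E,3E)-1-[(tert-butyldimethylsilyl)oxy]penta-1,3-diene | C/C=C/C=C/O[Si](C)(C)C(C)(C)C | intermediate
3 | methacrolein | CC(=C)C=O | starting material
4 | (1S,2R,5R)-2-[(tert-butyldimethylsilyl)oxy]-1,5-dimethylcyclohex-3-ene-1-carbaldehyde | O=C[C@@]1(C)C[C@@H](C)C=C[C@H]1O[Si](C)(C)C(C)(C)C | intermediate
5 | vinylzinc alkoxide of the (S)-allylic alcohol from 4 (not isolated) | C=C[Zn]O[C@@H](C=C)[C@@]1(C)C[C@@H](C)C=C[C@H]1O[Si](C)(C)C(C)(C)C | intermediate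
6 | (1S)-1-[(1R,2R,5R)-2-[(tert-butyldimethylsilyl)oxy]-1,5-dimethylcyclohex-3-en-1-yl]prop-2-en-1-yl propanoate | CCC(=O)O[C@@H](C=C)[C@@]1(C)C[C@@H](C)C=C[C@H]1O[Si](C)(C)C(C)(C)C | intermediate
7 | (1S)-1-[(1S,2R,5R)-2-hydroxy-1,5-dimethylcyclohex-3-en-1-yl]prop-2-en-1-yl propanoate (not isolated) | CCC(=O)O[C@@H](C=C)[C@@]1(C)C[C@@H](C)C=C[C@H]1O | intermediate
8 | (1S)-1-[(1R,2R,5R)-2-(acetyloxy)-1,5-dimethylcyclohex-3-en-1-yl]prop-2-en-1-yl propanoate | CCC(=O)O[C@@H](C=C)[C@@]1(C)C[C@@H](C)C=C[C@H]1OC(C)=O | intermediate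
9 | allylic hydroperoxide: C13–OOH anti to the C14 acetate, C11=C12 (not isolated) | CCC(=O)O[C@@H](C=C)[C@@]1(C)CC(C)=C[C@H](OO)[C@H]1OC(C)=O | intermediate
10 | (1S)-1-[(1R,6S)-6-(acetyloxy)-1,3-dimethyl-5-oxocyclohex-3-en-1-yl]prop-2-en-1-yl propanoate | CCC(=O)O[C@@H](C=C)[C@@]1(C)CC(C)=CC(=O)[C@H]1OC(C)=O | intermediate
11 | (1S)-1-[(1R,6S)-6-(acetyloxy)-5-[(tert-butyldimethylsilyl)oxy]-1,3-dimethylcyclohexa-2,4-dien-1-yl]prop-2-en-1-yl propanoate | CCC(=O)O[C@@H](C=C)[C@@]1(C)C=C(C)C=C(O[Si](C)(C)C(C)(C)C)[C@H]1OC(C)=O | intermediate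
12 | but-2-yn-1-ol | CC#CCO | starting material
13 | sodium cyclic (Z)-vinylalanate of 12 (not isolated) | [Na+].CC1=CCO[Al-]1(OCCOC)OCCOC | intermediate
14 | (2Z)-3-bromobut-2-en-1-ol | Br/C(C)=C\CO | intermediate
15 | (2Z)-3-bromobut-2-enal | Br/C(C)=C\C=O | intermediate
16 | propyne | CC#C | starting material
17 | (2Z,4R)-2-bromohept-2-en-5-yn-4-ol | Br/C(C)=C\[C@@H](O)C#CC | intermediate
18 | five-membered oxamagnesacycle (O–Mg–C17=C8–C7), vinyl on C8 (not isolated) | Br/C(C)=C\[C@H]1O[Mg]C(C)=C1C=C | intermediate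
19 | (4R,5Z)-6-bromo-3-ethenyl-4-hydroxy-2-methylhepta-2,5-dienoic acid, C7 and CO2H cis (not isolated) | Br/C(C)=C\[C@@H](O)/C(C=C)=C(C)\C(O)=O | intermediate
20 | (5R)-5-[(1Z)-2-bromoprop-1-en-1-yl]-4-ethenyl-3-methylfuran-2(5H)-one | Br/C(C)=C\[C@H]1OC(=O)C(C)=C1C=C | intermediate
21 | (2R)-2-[(1Z)-2-bromoprop-1-en-1-yl]-4-methyl-5-oxo-2,5-dihydrofuran-3-carbaldehyde (not isolated) | Br/C(C)=C\[C@H]1OC(=O)C(C)=C1C=O | intermediate
22 | (5R)-5-[(1Z)-2-bromoprop-1-en-1-yl]-4-(hydroxymethyl)-3-methylfuran-2(5H)-one | Br/C(C)=C\[C@H]1OC(=O)C(C)=C1CO | intermediate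
23 | B-alkyl-9-BBN from 11, boron on C4 (not isolated) | CCC(=O)O[C@@H](CCB1C2CCCC1CCC2)[C@@]1(C)C=C(C)C=C(O[Si](C)(C)C(C)(C)C)[C@H]1OC(C)=O | intermediate
24 | (1S,4Z)-1-[(1R,6S)-6-(acetyloxy)-5-[(tert-butyldimethylsilyl)oxy]-1,3-dimethylcyclohexa-2,4-dien-1-yl]-5-[(2R)-3-(hydroxymethyl)-4-methyl-5-oxo-2,5-dihydrofuran-2-yl]-4-methylpent-4-en-1-yl propanoate | CCC(=O)O[C@@H](CC/C(C)=C\[C@H]1OC(=O)C(C)=C1CO)[C@@]1(C)C=C(C)C=C(O[Si](C)(C)C(C)(C)C)[C@H]1OC(C)=O | intermediate
25 | C9 methanesulfonate of 24 (not isolated) | CCC(=O)O[C@@H](CC/C(C)=C\[C@H]1OC(=O)C(C)=C1COS(C)(=O)=O)[C@@]1(C)C=C(C)C=C(O[Si](C)(C)C(C)(C)C)[C@H]1OC(C)=O | intermediate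
26 | C9 bromide corresponding to 24 (3-(bromomethyl)furanone) | CCC(=O)O[C@@H](CC/C(C)=C\[C@H]1OC(=O)C(C)=C1CBr)[C@@]1(C)C=C(C)C=C(O[Si](C)(C)C(C)(C)C)[C@H]1OC(C)=O | intermediate
27 | C9 allyl radical from 26 (not isolated) | CCC(=O)O[C@@H](CC/C(C)=C\[C@H]1OC(=O)C(C)=C1[CH2])[C@@]1(C)C=C(C)C=C(O[Si](C)(C)C(C)(C)C)[C@H]1OC(C)=O | intermediate
28 | O-silylated macrocyclic enone (silyloxocarbenium ion) (not isolated) | CCC(=O)O[C@H]1CC/C(C)=C\[C@H]2OC(=O)C(C)=C2C[C@@H]2C(C)=CC(=[O+][Si](C)(C)C(C)(C)C)[C@@H](OC(C)=O)[C@@]12C | intermediate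
29 | CNP0109273.3, (1R,2S,5Z,7R,10R,14S)-14-acetoxy-13-oxo-2-propanoyloxybriara-5,8(17),11-trien-19,7-olide | CCC(=O)O[C@H]1CC/C(C)=C\[C@H]2OC(=O)C(C)=C2C[C@@H]2C(C)=CC(=O)[C@@H](OC(C)=O)[C@@]12C | target

**Step count**

Total: 14 steps. Longest linear sequence: 9 steps (steps 1–6, then 12–14). The West branch is 5 steps (7–11) before the union.

**Steps most likely to fail, with fallbacks**

Step 14 (radical ring closure). The ten-membered ring may close slowly, giving reduction or oligomers, or with the cis ring fusion at C10. The fallback forms the same C9–C10 bond between the two fragments, where the radical is free to approach anti to the pseudoaxial C1 substituent, and closes the ring at C4–C5 instead. It sets out from 22 and 11. Alcohol 22 is converted with MsCl/iPr2NEt through (5R)-5-[(1Z)-2-bromoprop-1-en-1-yl]-4-[(methanesulfonyloxy)methyl]-3-methylfuran-2(5H)-one F1 and LiBr into (5R)-4-(bromomethyl)-5-[(1Z)-2-bromoprop-1-en-1-yl]-3-methylfuran-2(5H)-one F2. Ir(ppy)3-photocatalysed coupling of F2 with an excess of 11 gives the C10-alkylated enone (1S)-1-[(1R,2R,6S)-6-(acetyloxy)-2-{[(2R)-2-[(1Z)-2-bromoprop-1-en-1-yl]-4-methyl-5-oxo-2,5-dihydrofuran-3-yl]methyl}-1,3-dimethyl-5-oxocyclohex-3-en-1-yl]prop-2-en-1-yl propanoate F3. 9-BBN at 0 °C, where the monosubstituted alkene should react before the hindered enone carbonyl, gives the C4 B-alkyl-9-BBN F4, and high-dilution Suzuki coupling (Pd(OAc)2, SPhos, K3PO4) returns to the route at 29.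

Step 6 (regiochemistry and survival of the silyl dienol ether). Enolisation could occur toward C14 or the C20 methyl, and the silyl ether must survive three further steps. The fallback uses a dienyl acetate made under thermodynamic, acid-catalysed conditions, which is more robust but a weaker radical acceptor. It sets out from 10. Isopropenyl acetate with TsOH at reflux gives the linear dienyl acetate (1S)-1-[(1R,6S)-5,6-bis(acetyloxy)-1,3-dimethylcyclohexa-2,4-dien-1-yl]prop-2-en-1-yl propanoate F5. 9-BBN gives the C4 borane F6, and coupling with 22 as in step 12 gives the dienyl acetate seco alcohol F7. MsCl/iPr2NEt gives the C9 mesylate F8 and LiBr the C9 bromide F9. The photoredox closure of step 14, now with loss of the enol acetyl group, returns to the route at 29.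

Step 5 (singlet-oxygen ene reaction). A cis-disubstituted cyclohexene reacts slowly with singlet oxygen, and hydrogen abstraction at C14 could compete. The fallback is a radical allylic oxidation with transposition and sets out from 8. Dirhodium tetracaprolactamate Rh2(cap)4 with t-BuOOH and K2CO3 in CH2Cl2 abstracts the tertiary allylic C11–H, and the allyl radical is trapped at the less hindered C13 terminus as the C13 tert-butyl peroxide (1S)-1-[(1R,6S)-6-(acetyloxy)-5-(tert-butylperoxy)-1,3-dimethylcyclohex-3-en-1-yl]prop-2-en-1-yl propanoate F10 (C13 epimers). F10 loses tert-butanol under the reaction conditions and returns to the route at 10.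

**Further compounds**

F1 | step 14 | (5R)-5-[(1Z)-2-bromoprop-1-en-1-yl]-4-[(methanesulfonyloxy)methyl]-3-methylfuran-2(5H)-one | Br/C(C)=C\[C@H]1OC(=O)C(C)=C1COS(C)(=O)=O
F2 | step 14 | (5R)-4-(bromomethyl)-5-[(1Z)-2-bromoprop-1-en-1-yl]-3-methylfuran-2(5H)-one | Br/C(C)=C\[C@H]1OC(=O)C(C)=C1CBr
F3 | step 14 | (1S)-1-[(1R,2R,6S)-6-(acetyloxy)-2-{[(2R)-2-[(1Z)-2-bromoprop-1-en-1-yl]-4-methyl-5-oxo-2,5-dihydrofuran-3-yl]methyl}-1,3-dimethyl-5-oxocyclohex-3-en-1-yl]prop-2-en-1-yl propanoate | CCC(=O)O[C@@H](C=C)[C@@]1(C)[C@H](CC2=C(C)C(=O)O[C@@H]2/C=C(/C)Br)C(C)=CC(=O)[C@H]1OC(C)=O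
F4 | step 14 | C4 B-alkyl-9-BBN of F3 | CCC(=O)O[C@@H](CCB2C3CCCC2CCC3)[C@@]1(C)[C@H](CC2=C(C)C(=O)O[C@@H]2/C=C(/C)Br)C(C)=CC(=O)[C@H]1OC(C)=O
F5 | step 6 | (1S)-1-[(1R,6S)-5,6-bis(acetyloxy)-1,3-dimethylcyclohexa-2,4-dien-1-yl]prop-2-en-1-yl propanoate | CCC(=O)O[C@@H](C=C)[C@@]1(C)C=C(C)C=C(OC(C)=O)[C@H]1OC(C)=O
F6 | step 6 | C4 B-alkyl-9-BBN of F5 | CCC(=O)O[C@@H](CCB1C2CCCC1CCC2)[C@@]1(C)C=C(C)C=C(OC(C)=O)[C@H]1OC(C)=O
F7 | step 6 | dienyl acetate seco alcohol (acetate analogue of 24) | CCC(=O)O[C@@H](CC/C(C)=C\[C@H]1OC(=O)C(C)=C1CO)[C@@]1(C)C=C(C)C=C(OC(C)=O)[C@H]1OC(C)=O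
F8 | step 6 | C9 mesylate of F7 | CCC(=O)O[C@@H](CC/C(C)=C\[C@H]1OC(=O)C(C)=C1COS(C)(=O)=O)[C@@]1(C)C=C(C)C=C(OC(C)=O)[C@H]1OC(C)=O
F9 | step 6 | C9 bromide from F8 (acetate analogue of 26) | CCC(=O)O[C@@H](CC/C(C)=C\[C@H]1OC(=O)C(C)=C1CBr)[C@@]1(C)C=C(C)C=C(OC(C)=O)[C@H]1OC(C)=O
F10 | step 5 | (1S)-1-[(1R,6S)-6-(acetyloxy)-5-(tert-butylperoxy)-1,3-dimethylcyclohex-3-en-1-yl]prop-2-en-1-yl propanoate (C13 epimers) | CCC(=O)O[C@@H](C=C)[C@@]1(C)CC(C)=CC(OOC(C)(C)C)[C@H]1OC(C)=O
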